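Count the incoming ligand against the starting complex before reading any rate.

| flask | starting complex | incoming ligand | leaving ligand | remark | time |
|---|---|---|---|---|---|
| midnight | 0.10 M | 0.11 M | 0.050 M | run made earlier |  |
| dusk | 0.15 M | 0.11 M | 0.050 M | run made earlier |  |
| green | 0.10 M | 0.110 M (in portions, 4, over 3.0 h) | 0.0500 M | first portion at the start, last at 3.0 h | 8.0 h |
| blue | 0.10 M | 0.110 M | 0.0500 M | everything together at the start | 8.0 h |
| ochre | 0.10 M | 0.110 M (fed, over 3.0 h) | 0.0500 M | all else is in the flask from the start; the feed brings no volume worth counting | 8.0 h |
| grey | 0.10 M (fed, over 3.0 h) | 0.110 M | 0.0500 M | all else is in the flask from the start; the feed brings no volume worth counting | 8.0 h |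

- midnight (time / h: side product / %, complex with two exchanged / %): 0.250: 0, 0.8; 0.667: 0.9, 2.2; 1.33: 4.6, 3.4; 2.00: 10.3, 5.4; 3.00: 17.6, 3.5; 4.00: 25.3, 4.4; 5.00: 31.3, 4.2
- dusk (time / min: side product / %, complex with two exchanged / %): 8.00: 0, 0.2; 12.0: 0.2, 0; 20.0: 0.2, 0.9; 25.0: 0, 0.3; 40.0: 1.6, 1.0; 60.0: 4.2, 2.5; 90.0: 7.4, 1.8

(scatter of a reading: 0.5 percentage points)

- percent here means starting complex units held: one side product counts as two
- what was read earlier has a scatter of 0.5 percentage points, one standard deviation

* which flask leads in amount of side product, in percent of the starting complex charged ("all alike" within 1.5 percentage points) (green / blue / ochre / grey / all alike)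
* how much side product is there at the end, in percent of the starting complex charged: green
* how much side product is there at the end, in percent of the starting complex charged: blue
* how much side product is there at the end, in percent of the starting complex charged: ochre
* how much side product is there at the end, in percent of the starting complex charged: grey

I named that count the allowance, 1.10, the incoming ligand charged per starting complex charged. Blue repeats the charges of midnight, so I followed midnight in slow motion.

In the first instants, at 0.250 h, midnight showed 0.8% of complex with two exchanged and 0% of side product. I read the complex with two exchanged as the forerunner, which meets starting complex to give side product. On that reading, each starting-complex unit in side product carries one incoming ligand.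

In the middle of the midnight run, from 2.00 h to 5.00 h, the forerunner read between 3.5% and 5.4%, while side product gained 21 percentage points.

For the end, I reckoned two things:

ceiling on side product = the smaller of the whole charge and the allowance = 100%

share of the ligand charge in side product = side product / allowance

At 5.00 h, midnight's reading gives a share of 28.5%. Green, blue, ochre and grey carry the same total charges, so they share one ceiling, and I looked to timing to part them at 8.0 h.

The forecast named blue as leader, with 37% for green, 45% for blue, 36% for ochre and 32% for grey: “Extrapolating blue gives about 45% at 8 h”. That blue figure needs a share of 40.9%, which fits within the charge.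

The flasks gave 36.4% for green, 37.0% for ochre and 38.6% for grey, and blue led with 43.8%. Grey stood 6.6 points above the forecast.

    starting complex + incoming ligand ⇌ leaving ligand + complex with one exchanged (K = 0.390, k = 0.0760 M⁻¹ min⁻¹)
    complex with one exchanged + incoming ligand ⇌ leaving ligand + complex with two exchanged (K = 5.00, k = 0.0630 M⁻¹ min⁻¹)
    complex with two exchanged + incoming ligand ⇌ leaving ligand + complex with three exchanged (K = 0.250, k = 0.180 M⁻¹ min⁻¹)
    starting complex + complex with two exchanged → side product (k = 0.230 M⁻¹ min⁻¹)

Blue's side product held 39.8% of its ligand charge, with 47% of that charge left at 8.00 h. At 80.0 h, blue gave 84.4% and green 84.2%, under their ceiling. The neighbouring flask, blue with 0.25 M of starting complex, has an allowance of 0.440. That makes incoming ligand the limiting reagent, with a ceiling of 44.0%. It gave 25.4%, a share of 57.7%, with 27.1% of its ligand charge left and 68.3% of its starting complex left.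

(The earlier runs and the new flask were computed with made-up constants.)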